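**Strategy.** The route rests on opening the ten-membered carbocycle (C1–C10) at its C1=C10 double bond, the α-branched enal in which C2 lies trans to the formyl carbon C14 and cis, across the ring, to C9. One intramolecular Horner–Wadsworth–Emmons olefination of a C1 aldehyde by a C10 phosphonothioacetate closes this ring and sets that geometry at once. Its acyclic precursor already holds the C6–C8 stereotriad (Evans syn-aldol, then catalyst-controlled reduction), the ring-cis C4=C5 alkene, the C8 isovalerate and the C15 PMB ether, with the methylene lactone masked as a bis-silylated 2-methylene-1,4-diol.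

Key step: step 18

Remark on the chemistry: atoms carry germacranolide numbers (carbocycle C1–C10; C11–C13 the methylene-lactone carbons, C12 the carbonyl; C14 the formyl carbon on C10; C15 the hydroxymethyl carbon on C4). Both ring alkenes are ring-cis and carry the CIP descriptor E. The target is (6R,7R,8R) with a trans-fused lactone. Zinc reagent 12 is taken as its commercial THF solution. The supplied precursor and product structures were checked against the target and needed no correction. The one design change is a TBDPS group on O12, so that the primary allylic silyl ether survives the acidic release of the C1 aldehyde.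

**Route**

Step 1
Reactants: 1 monomethyl itaconate
Product: 2 methyl 3-(hydroxymethyl)but-3-enoate
Conditions: BH3·THF (1.05 equiv), THF, −15 to 0 °C; then H2O
Reagents that add atoms: none
Why: Chemoselective borane reduction of a carboxylic acid (via the acyloxyborane) in the presence of a methyl ester; one equivalent of BH3 is consumed by the acid, so no B–H should remain to hydroborate the alkene.

Step 2
Reactants: 2 methyl 3-(hydroxymethyl)but-3-enoate
Product: 3 methyl 3-{[tert-butyl(diphenyl)silyl]oxymethyl}but-3-enoate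
Conditions: TBDPSCl, imidazole, CH2Cl2, 0 °C to rt
Reagents that add atoms: tert-butyl(chloro)diphenylsilane, CC(C)(C)[Si](Cl)(c1ccccc1)c1ccccc1
Why: Standard silylation of a primary allylic alcohol; it also prevents lactonisation of 2, and the TBDPS ether is robust enough for the acidic acetal hydrolysis of step 17.

Step 3
Reactants: 3 methyl 3-{[tert-butyl(diphenyl)silyl]oxymethyl}but-3-enoate
Product: 4 3-{[tert-butyl(diphenyl)silyl]oxymethyl}but-3-enoic acid
Conditions: LiOH·H2O, THF/H2O (3:1), 0 °C; then 1 M HCl to pH 4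
Reagents that add atoms: lithium hydroxide, [Li+].[OH-]
Why: Saponification of an unhindered methyl ester at 0 °C should be faster than base-induced migration of the 1,1-disubstituted alkene into conjugation.

Step 4
Reactants: 4 3-{[tert-butyl(diphenyl)silyl]oxymethyl}but-3-enoic acid; 5 (S)-4-benzyl-1,3-oxazolidin-2-one
Product: 7 (S)-4-benzyl-3-(3-{[tert-butyl(diphenyl)silyl]oxymethyl}but-3-enoyl)-1,3-oxazolidin-2-one, via mixed pivalic anhydride 6 (not isolated)
Conditions: t-BuCOCl, Et3N, THF, −20 °C; then 5, LiCl, −20 °C to rt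
Reagents that add atoms: none
Why: N-Acylation of the oxazolidinone through a mixed anhydride (LiCl/Et3N protocol), mild enough to leave the β,γ-alkene in place.

Step 5
Reactants: 8 but-2-yne-1,4-diol
Product: 9 4-[(4-methoxybenzyl)oxy]but-2-yn-1-ol
Conditions: NaH (1.0 equiv), PMBCl (1.0 equiv), n-Bu4NI (cat.), THF/DMF, 0 °C to rt; 8 in threefold excess
Reagents that add atoms: 4-methoxybenzyl chloride, COc1ccc(CCl)cc1
Why: Williamson etherification; the excess of the symmetrical diol biases the outcome toward the mono-ether.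

Step 6
Reactants: 9 4-[(4-methoxybenzyl)oxy]but-2-yn-1-ol
Product: 11 (Z)-3-iodo-4-[(4-methoxybenzyl)oxy]but-2-en-1-ol, via cyclic alkenylalanate 10 (not isolated)
Conditions: NaAlH2(OCH2CH2OMe)2 (1.5 equiv), THF, 0 °C; EtOAc; then I2, −78 to 0 °C
Reagents that add atoms: iodine, II
Why: Alkoxide-directed trans-hydroalumination of a propargylic alcohol puts aluminium on the distal alkyne carbon (C4) in a five-membered alanate, and iodinolysis with retention gives the iodoalkene with iodine cis to the hydroxymethyl carbon (C6); iodine is added cold to outrun β-alkoxide loss to an allene.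

Step 7
Reactants: 11 (Z)-3-iodo-4-[(4-methoxybenzyl)oxy]but-2-en-1-ol; 12 [2-(1,3-dioxolan-2-yl)ethyl]zinc bromide
Product: 13 (E)-5-(1,3-dioxolan-2-yl)-3-{[(4-methoxybenzyl)oxy]methyl}pent-2-en-1-ol
Conditions: 12 (2.5 equiv), [1,1′-bis(diphenylphosphino)ferrocene]dichloropalladium PdCl2(dppf) (5 mol %), THF/DMF, 45 °C
Reagents that add atoms: none
Why: Negishi sp2–sp3 cross-coupling proceeds with retention at the alkenyl carbon, so the C1–C3 chain ends up cis to C6 (the ring-cis C4=C5 geometry); the bidentate ligand suppresses β-hydride elimination and the excess zinc reagent covers the free hydroxyl.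

Step 8
Reactants: 13 (E)-5-(1,3-dioxolan-2-yl)-3-{[(4-methoxybenzyl)oxy]methyl}pent-2-en-1-ol
Product: 14 (E)-5-(1,3-dioxolan-2-yl)-3-{[(4-methoxybenzyl)oxy]methyl}pent-2-enal
Conditions: MnO2 (20 equiv), CH2Cl2, rt
Reagents that add atoms: none
Why: Allylic oxidation with MnO2 is neutral and heterogeneous, conditions under which β,β-disubstituted enals normally keep their alkene geometry (formyl group cis to the dioxolanylethyl chain).

Step 9
Reactants: 15 (diethoxyphosphoryl)acetic acid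
Product: 16 S-ethyl 2-(diethoxyphosphoryl)ethanethioate
Conditions: EtSH, DCC, DMAP (cat.), CH2Cl2, 0 °C to rt
Reagents that add atoms: ethanethiol, CCS
Why: Steglich-type thioesterification of an unhindered carboxylic acid.

Step 10
Reactants: 7 (S)-4-benzyl-3-(3-{[tert-butyl(diphenyl)silyl]oxymethyl}but-3-enoyl)-1,3-oxazolidin-2-one; 14 (E)-5-(1,3-dioxolan-2-yl)-3-{[(4-methoxybenzyl)oxy]methyl}pent-2-enal
Product: 18 (S)-4-benzyl-3-[(2S,3R,4E)-2-(3-{[tert-butyl(diphenyl)silyl]oxy}prop-1-en-2-yl)-7-(1,3-dioxolan-2-yl)-3-hydroxy-5-{[(4-methoxybenzyl)oxy]methyl}hept-4-enoyl]-1,3-oxazolidin-2-one, via Z-boron dienolate 17 (not isolated)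
Conditions: n-Bu2BOTf, Et3N, CH2Cl2, −78 to 0 °C; 14, −78 to −10 °C; pH 7 buffer, MeOH, 30% H2O2, 0 °C
Reagents that add atoms: none
Why: Evans syn-aldol: the Z-boron dienolate reacts at its α-carbon through a Zimmerman–Traxler chair and the benzyl group of the (S)-auxiliary blocks one enolate face, so C7 and C6 are set syn with the absolute sense needed for the trans-fused lactone.

Step 11
Reactants: 18 the syn-aldol adduct
Product: 19 (2S,3R,4E)-2-(3-{[tert-butyl(diphenyl)silyl]oxy}prop-1-en-2-yl)-7-(1,3-dioxolan-2-yl)-3-hydroxy-N-methoxy-5-{[(4-methoxybenzyl)oxy]methyl}-N-methylhept-4-enamide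
Conditions: MeNHOMe·HCl, AlMe3, CH2Cl2, −20 to 0 °C; aq. Rochelle salt
Reagents that add atoms: N,O-dimethylhydroxylamine hydrochloride, CNOC.Cl
Why: Weinreb transamidation of a β-hydroxy imide with the aluminium amide, directed to the exocyclic carbonyl by chelation to the free C6 hydroxyl; the auxiliary is recovered.

Step 12
Reactants: 19 the β-hydroxy Weinreb amide
Product: 20 (2S,3R,4E)-3-{[tert-butyl(dimethyl)silyl]oxy}-2-(3-{[tert-butyl(diphenyl)silyl]oxy}prop-1-en-2-yl)-7-(1,3-dioxolan-2-yl)-N-methoxy-5-{[(4-methoxybenzyl)oxy]methyl}-N-methylhept-4-enamide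
Conditions: TBSOTf, 2,6-lutidine, CH2Cl2, −78 °C
Reagents that add atoms: tert-butyldimethylsilyl trifluoromethanesulfonate, CC(C)(C)[Si](C)(C)OS(=O)(=O)C(F)(F)F
Why: Silyl triflate silylation of a hindered secondary allylic alcohol is fast at −78 °C, well below the temperature at which the dioxolane is activated.

Step 13
Reactants: 20 the silylated Weinreb amide; 21 dibromomethane
Product: 22 (3S,4R,5E)-1-bromo-4-{[tert-butyl(dimethyl)silyl]oxy}-3-(3-{[tert-butyl(diphenyl)silyl]oxy}prop-1-en-2-yl)-8-(1,3-dioxolan-2-yl)-6-{[(4-methoxybenzyl)oxy]methyl}oct-5-en-2-one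
Conditions: 21 (3 equiv), MeLi·LiBr (2.8 equiv, dropwise), THF, −78 °C; sat. NH4Cl
Reagents that add atoms: none
Why: Bromomethyllithium, formed in the flask by bromine–lithium exchange, adds once to the Weinreb amide because the chelated tetrahedral adduct survives until the quench, giving the α-bromo ketone that carries C9 (carbenoid homologation of a Weinreb amide).

Step 14
Reactants: 22 the α-bromo ketone
Product: 23 (2S,3R,4R,5E)-1-bromo-4-{[tert-butyl(dimethyl)silyl]oxy}-3-(3-{[tert-butyl(diphenyl)silyl]oxy}prop-1-en-2-yl)-8-(1,3-dioxolan-2-yl)-6-{[(4-methoxybenzyl)oxy]methyl}oct-5-en-2-ol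
Conditions: (S)-2-methyl-CBS-oxazaborolidine (0.5 equiv), catecholborane, toluene/CH2Cl2, −78 to −40 °C; MeOH; pH 7 buffer
Reagents that add atoms: none
Why: Corey–Bakshi–Shibata reduction: the (S)-oxazaborolidine binds the ketone with CH2Br as the small and the branched C7 as the large substituent, so hydride should add to the face that gives the C8 configuration of the target (descriptor S here only because Br outranks C7); catecholborane does not hydroborate the alkenes.

Step 15
Reactants: 23 the bromohydrin; 24 isovaleric anhydride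
Product: 25 (2S,3R,4R,5E)-1-bromo-4-{[tert-butyl(dimethyl)silyl]oxy}-3-(3-{[tert-butyl(diphenyl)silyl]oxy}prop-1-en-2-yl)-8-(1,3-dioxolan-2-yl)-6-{[(4-methoxybenzyl)oxy]methyl}oct-5-en-2-yl 3-methylbutanoate
Conditions: 24 (2 equiv), DMAP (0.2 equiv), pyridine, CH2Cl2, 0 °C to rt
Reagents that add atoms: none
Why: DMAP-catalysed acylation of the secondary alcohol; pyridine is too weak a base to close the bromohydrin to an epoxide, and the ester is in place before any C14 carboxyl derivative exists, so O8 cannot lactonise later.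

Step 16
Reactants: 25 the bromo isovalerate; 16 S-ethyl 2-(diethoxyphosphoryl)ethanethioate
Product: 27 S-ethyl (4R,5R,6R,7E)-6-{[tert-butyl(dimethyl)silyl]oxy}-5-(3-{[tert-butyl(diphenyl)silyl]oxy}prop-1-en-2-yl)-2-(diethoxyphosphoryl)-10-(1,3-dioxolan-2-yl)-8-{[(4-methoxybenzyl)oxy]methyl}-4-[(3-methylbutanoyl)oxy]dec-7-enethioate (both C2 epimers), via sodium phosphonate enolate 26 (not isolated)
Conditions: 16 (1.5 equiv), NaH (1.4 equiv), DMF, 0 °C; then 25, NaI (0.5 equiv), 50 °C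
Reagents that add atoms: none
Why: SN2 C-alkylation of a soft, weakly basic phosphonate-stabilised enolate by a primary bromide with iodide catalysis (in situ Finkelstein); this forms the C9–C10 bond, and the new C10 centre is lost in step 18.

Step 17
Reactants: 27 the phosphonate acetal
Product: 28 S-ethyl (4R,5R,6R,7E)-6-{[tert-butyl(dimethyl)silyl]oxy}-5-(3-{[tert-butyl(diphenyl)silyl]oxy}prop-1-en-2-yl)-2-(diethoxyphosphoryl)-8-{[(4-methoxybenzyl)oxy]methyl}-4-[(3-methylbutanoyl)oxy]-11-oxoundec-7-enethioate (both C2 epimers)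
Conditions: PPTS (0.3 equiv), acetone/H2O (10:1), 55 °C
Reagents that add atoms: water, O
Why: Mild acid-catalysed hydrolysis of the dioxolane; the secondary TBS and primary TBDPS ethers, the PMB ether and both esters should tolerate pyridinium tosylate in wet acetone.

Step 18
Reactants: 28 the acyclic aldehyde phosphonate
Product: 30 S-ethyl (1E,5E,7R,8R,9R)-7-{[tert-butyl(dimethyl)silyl]oxy}-8-(3-{[tert-butyl(diphenyl)silyl]oxy}prop-1-en-2-yl)-5-{[(4-methoxybenzyl)oxy]methyl}-9-[(3-methylbutanoyl)oxy]cyclodeca-1,5-diene-1-carbothioate, via oxaphosphetane 29 (not isolated)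
Conditions: LiCl (20 equiv), DBU (10 equiv), MeCN, 25 °C; 28 added by syringe pump over 12 h to a final 1 mM
Reagents that add atoms: none
Why: DBU, with Li+ chelating the phosphoryl and thioester oxygens, deprotonates C10 of 28; the stabilised carbanion adds reversibly to the C1 aldehyde and oxaphosphetane 29 collapses by syn-elimination of diethyl phosphate to give the C1=C10 bond (Masamune–Roush form of the intramolecular Horner–Wadsworth–Emmons macrocyclisation, here at the small end of its ring-size range). The ten-membered carbocycle closes by 10-exo-trig attack of C10 on the formyl carbon under pseudo-high dilution, so that ring closure can outpace dimerisation. No stereocentre is created; the epimeric phosphonate carbon becomes sp2. The one selectivity needed is C2 trans to the thioester carbon C14 (C2 cis to C9 across the ring), and it rests on the thermodynamic preference of the reversible addition of a stabilised α-branched phosphonate; the ring could hold either geometry, so no help from strain is assumed. Closure is favoured by the cis C4=C5 bond and the substituted C6–C8 segment, which fold the chain, and it is protected by the masked acrylate (no Michael acceptor) and by the acylated O8 (no lactonisation onto C14).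

Step 19
Reactants: 30 the macrocyclic thioester
Product: 31 (1E,5E,7R,8R,9R)-7-{[tert-butyl(dimethyl)silyl]oxy}-8-(3-{[tert-butyl(diphenyl)silyl]oxy}prop-1-en-2-yl)-5-{[(4-methoxybenzyl)oxy]methyl}-9-[(3-methylbutanoyl)oxy]cyclodeca-1,5-diene-1-carbaldehyde
Conditions: Et3SiH (3 equiv), Pd/CaCO3 poisoned with Pb(OAc)2 (10 mol % Pd), acetone, rt
Reagents that add atoms: none
Why: Fukuyama reduction: zerovalent palladium inserts into the acyl–sulfur bond and the acyl palladium is reduced by the silane to the aldehyde, leaving the isovalerate untouched; the poisoned catalyst is chosen to spare the 1,1-disubstituted and conjugated alkenes.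

Step 20
Reactants: 31 the bis-silylated enal
Product: 32 (1E,5E,7R,8S,9R)-7-hydroxy-8-(3-hydroxyprop-1-en-2-yl)-5-{[(4-methoxybenzyl)oxy]methyl}-9-[(3-methylbutanoyl)oxy]cyclodeca-1,5-diene-1-carbaldehyde
Conditions: HF·pyridine, pyridine, THF, 0 °C to rt
Reagents that add atoms: none
Why: Fluoride cleavage of both silyl ethers in a buffered, weakly acidic medium, chosen to avoid the base-induced 1,3-acyl shift from O8 to O6 that a basic fluoride source could cause.

Step 21
Reactants: 32 the 2-methylene-1,4-diol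
Product: 35 (6R,7R,8R)-15-[(4-methoxybenzyl)oxy]-8-(3-methylbutanoyloxy)-14-oxogermacra-1(10),4,11(13)-trien-12,6-olide, via C12 hydroxy-enal 33 (not isolated), via C12 lactol 34 (not isolated)
Conditions: TEMPO (0.2 equiv), PhI(OAc)2 (2.5 equiv), CH2Cl2, rt
Reagents that add atoms: none
Why: Oxoammonium oxidation is selective for the primary allylic alcohol; the resulting enal is trapped by the C6 hydroxyl as lactol 34, which is oxidised on to the α-methylene-γ-butyrolactone (oxidative lactonisation of a 1,4-diol); C6 and C7 are untouched, so the trans ring fusion follows from step 10.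

Step 22
Reactants: 35 the PMB-protected lactone
Product: 36 (6R,7R,8R)-15-hydroxy-8-(3-methylbutanoyloxy)-14-oxogermacra-1(10),4,11(13)-trien-12,6-olide (target)
Conditions: DDQ (1.5 equiv), CH2Cl2/pH 7 phosphate buffer (10:1), 0 °C
Reagents that add atoms: none
Why: Oxidative cleavage of the electron-rich PMB ether by DDQ (hydride abstraction, then hydrolysis of the benzylic oxocarbenium ion) under buffered conditions that should leave the enal, the methylene lactone and the isovalerate intact.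

**Compound list**

1 | monomethyl itaconate | C=C(CC(=O)OC)C(=O)O | starting material
2 | methyl 3-(hydroxymethyl)but-3-enoate | C=C(CO)CC(=O)OC | intermediate
3 | methyl 3-{[tert-butyl(diphenyl)silyl]oxymethyl}but-3-enoate | C=C(CO[Si](c1ccccc1)(c1ccccc1)C(C)(C)C)CC(=O)OC | intermediate
4 | 3-{[tert-butyl(diphenyl)silyl]oxymethyl}but-3-enoic acid | C=C(CO[Si](c1ccccc1)(c1ccccc1)C(C)(C)C)CC(=O)O | intermediate
5 | (S)-4-benzyl-1,3-oxazolidin-2-one | O=C1N[C@@H](Cc2ccccc2)CO1 | starting material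
6 | mixed anhydride of 4 with pivalic acid | C=C(CO[Si](c1ccccc1)(c1ccccc1)C(C)(C)C)CC(=O)OC(=O)C(C)(C)C | intermediate
7 | (S)-4-benzyl-3-(3-{[tert-butyl(diphenyl)silyl]oxymethyl}but-3-enoyl)-1,3-oxazolidin-2-one | C=C(CO[Si](c1ccccc1)(c1ccccc1)C(C)(C)C)CC(=O)N1C(=O)OC[C@@H]1Cc1ccccc1 | intermediate
8 | but-2-yne-1,4-diol | OCC#CCO | starting material
9 | 4-[(4-methoxybenzyl)oxy]but-2-yn-1-ol | OCC#CCOCc1ccc(OC)cc1 | intermediate
10 | sodium cyclic alkenylalanate (Al on C4, ring oxygen from the C6 alkoxide) | [Na+].COCCO[Al-]1(OCCOC)OCC=C1COCc1ccc(OC)cc1 | intermediate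
11 | (Z)-3-iodo-4-[(4-methoxybenzyl)oxy]but-2-en-1-ol | OC/C=C(\I)COCc1ccc(OC)cc1 | intermediate
12 | [2-(1,3-dioxolan-2-yl)ethyl]zinc bromide | Br[Zn]CCC1OCCO1 | starting material
13 | (E)-5-(1,3-dioxolan-2-yl)-3-{[(4-methoxybenzyl)oxy]methyl}pent-2-en-1-ol | OC/C=C(\CCC1OCCO1)COCc1ccc(OC)cc1 | intermediate
14 | (E)-5-(1,3-dioxolan-2-yl)-3-{[(4-methoxybenzyl)oxy]methyl}pent-2-enal | O=C/C=C(\CCC1OCCO1)COCc1ccc(OC)cc1 | intermediate
15 | (diethoxyphosphoryl)acetic acid | CCOP(=O)(CC(=O)O)OCC | starting material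
16 | S-ethyl 2-(diethoxyphosphoryl)ethanethioate | CCOP(=O)(CC(=O)SCC)OCC | intermediate
17 | Z-dibutylboron dienolate of 7 | C=C(CO[Si](c1ccccc1)(c1ccccc1)C(C)(C)C)/C=C(/N1C(=O)OC[C@@H]1Cc1ccccc1)OB(CCCC)CCCC | intermediate
18 | (S)-4-benzyl-3-[(2S,3R,4E)-2-(3-{[tert-butyl(diphenyl)silyl]oxy}prop-1-en-2-yl)-7-(1,3-dioxolan-2-yl)-3-hydroxy-5-{[(4-methoxybenzyl)oxy]methyl}hept-4-enoyl]-1,3-oxazolidin-2-one | C=C(CO[Si](c1ccccc1)(c1ccccc1)C(C)(C)C)[C@@H]([C@H](O)/C=C(/COCc1ccc(OC)cc1)CCC1OCCO1)C(=O)N1C(=O)OC[C@@H]1Cc1ccccc1 | intermediate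
19 | (2S,3R,4E)-2-(3-{[tert-butyl(diphenyl)silyl]oxy}prop-1-en-2-yl)-7-(1,3-dioxolan-2-yl)-3-hydroxy-N-methoxy-5-{[(4-methoxybenzyl)oxy]methyl}-N-methylhept-4-enamide | C=C(CO[Si](c1ccccc1)(c1ccccc1)C(C)(C)C)[C@@H]([C@H](O)/C=C(/COCc1ccc(OC)cc1)CCC1OCCO1)C(=O)N(C)OC | intermediate
20 | 3-O-TBS ether of 19, (2S,3R,4E) | C=C(CO[Si](c1ccccc1)(c1ccccc1)C(C)(C)C)[C@@H]([C@H](O[Si](C)(C)C(C)(C)C)/C=C(/COCc1ccc(OC)cc1)CCC1OCCO1)C(=O)N(C)OC | intermediate
21 | dibromomethane | BrCBr | starting material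
22 | (3S,4R,5E)-1-bromo-4-{[tert-butyl(dimethyl)silyl]oxy}-3-(3-{[tert-butyl(diphenyl)silyl]oxy}prop-1-en-2-yl)-8-(1,3-dioxolan-2-yl)-6-{[(4-methoxybenzyl)oxy]methyl}oct-5-en-2-one | C=C(CO[Si](c1ccccc1)(c1ccccc1)C(C)(C)C)[C@@H]([C@H](O[Si](C)(C)C(C)(C)C)/C=C(/COCc1ccc(OC)cc1)CCC1OCCO1)C(=O)CBr | intermediate
23 | (2S,3R,4R,5E)-1-bromo-4-{[tert-butyl(dimethyl)silyl]oxy}-3-(3-{[tert-butyl(diphenyl)silyl]oxy}prop-1-en-2-yl)-8-(1,3-dioxolan-2-yl)-6-{[(4-methoxybenzyl)oxy]methyl}oct-5-en-2-ol | C=C(CO[Si](c1ccccc1)(c1ccccc1)C(C)(C)C)[C@@H]([C@H](O[Si](C)(C)C(C)(C)C)/C=C(/COCc1ccc(OC)cc1)CCC1OCCO1)[C@H](O)CBr | intermediate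
24 | isovaleric anhydride | CC(C)CC(=O)OC(=O)CC(C)C | starting material
25 | 3-methylbutanoate of 23, (2S,3R,4R,5E) | C=C(CO[Si](c1ccccc1)(c1ccccc1)C(C)(C)C)[C@@H]([C@H](O[Si](C)(C)C(C)(C)C)/C=C(/COCc1ccc(OC)cc1)CCC1OCCO1)[C@H](OC(=O)CC(C)C)CBr | intermediate
26 | sodium enolate of 16 | [Na+].CCOP(=O)(OCC)[CH-]C(=O)SCC | intermediate
27 | S-ethyl (4R,5R,6R,7E)-6-{[tert-butyl(dimethyl)silyl]oxy}-5-(3-{[tert-butyl(diphenyl)silyl]oxy}prop-1-en-2-yl)-2-(diethoxyphosphoryl)-10-(1,3-dioxolan-2-yl)-8-{[(4-methoxybenzyl)oxy]methyl}-4-[(3-methylbutanoyl)oxy]dec-7-enethioate (C2 epimers) | C=C(CO[Si](c1ccccc1)(c1ccccc1)C(C)(C)C)[C@@H]([C@H](O[Si](C)(C)C(C)(C)C)/C=C(/COCc1ccc(OC)cc1)CCC1OCCO1)[C@H](OC(=O)CC(C)C)CC(C(=O)SCC)P(=O)(OCC)OCC | intermediate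
28 | S-ethyl (4R,5R,6R,7E)-6-{[tert-butyl(dimethyl)silyl]oxy}-5-(3-{[tert-butyl(diphenyl)silyl]oxy}prop-1-en-2-yl)-2-(diethoxyphosphoryl)-8-{[(4-methoxybenzyl)oxy]methyl}-4-[(3-methylbutanoyl)oxy]-11-oxoundec-7-enethioate (C2 epimers) | C=C(CO[Si](c1ccccc1)(c1ccccc1)C(C)(C)C)[C@@H]([C@H](O[Si](C)(C)C(C)(C)C)/C=C(/COCc1ccc(OC)cc1)CCC=O)[C@H](OC(=O)CC(C)C)CC(C(=O)SCC)P(=O)(OCC)OCC | intermediate
29 | lithium oxaphosphetane spanning C1 and C10 of the closing ring | C=C(CO[Si](c1ccccc1)(c1ccccc1)C(C)(C)C)[C@H]1[C@H](O[Si](C)(C)C(C)(C)C)/C=C(/COCc2ccc(OC)cc2)CCC2OP([O-])(OCC)(OCC)C2(C(=O)SCC)C[C@H]1OC(=O)CC(C)C.[Li+] | intermediate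
30 | S-ethyl (1E,5E,7R,8R,9R)-7-{[tert-butyl(dimethyl)silyl]oxy}-8-(3-{[tert-butyl(diphenyl)silyl]oxy}prop-1-en-2-yl)-5-{[(4-methoxybenzyl)oxy]methyl}-9-[(3-methylbutanoyl)oxy]cyclodeca-1,5-diene-1-carbothioate | C=C(CO[Si](c1ccccc1)(c1ccccc1)C(C)(C)C)[C@H]1[C@H](O[Si](C)(C)C(C)(C)C)/C=C(/COCc2ccc(OC)cc2)CC/C=C(/C(=O)SCC)C[C@H]1OC(=O)CC(C)C | intermediate
31 | (1E,5E,7R,8R,9R)-7-{[tert-butyl(dimethyl)silyl]oxy}-8-(3-{[tert-butyl(diphenyl)silyl]oxy}prop-1-en-2-yl)-5-{[(4-methoxybenzyl)oxy]methyl}-9-[(3-methylbutanoyl)oxy]cyclodeca-1,5-diene-1-carbaldehyde | C=C(CO[Si](c1ccccc1)(c1ccccc1)C(C)(C)C)[C@H]1[C@H](O[Si](C)(C)C(C)(C)C)/C=C(/COCc2ccc(OC)cc2)CC/C=C(/C=O)C[C@H]1OC(=O)CC(C)C | intermediate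
32 | (1E,5E,7R,8S,9R)-7-hydroxy-8-(3-hydroxyprop-1-en-2-yl)-5-{[(4-methoxybenzyl)oxy]methyl}-9-[(3-methylbutanoyl)oxy]cyclodeca-1,5-diene-1-carbaldehyde | C=C(CO)[C@H]1[C@H](O)/C=C(/COCc2ccc(OC)cc2)CC/C=C(/C=O)C[C@H]1OC(=O)CC(C)C | intermediate
33 | (1E,5E,7R,8S,9R)-7-hydroxy-5-{[(4-methoxybenzyl)oxy]methyl}-9-[(3-methylbutanoyl)oxy]-8-(3-oxoprop-1-en-2-yl)cyclodeca-1,5-diene-1-carbaldehyde | C=C(C=O)[C@H]1[C@H](O)/C=C(/COCc2ccc(OC)cc2)CC/C=C(/C=O)C[C@H]1OC(=O)CC(C)C | intermediate
34 | 6,12-lactol of 33 (C12 epimers; 6R,7R,8R) | C=C1C(O)O[C@@H]2/C=C(/COCc3ccc(OC)cc3)CC/C=C(/C=O)C[C@@H](OC(=O)CC(C)C)[C@@H]12 | intermediate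
35 | (6R,7R,8R)-15-[(4-methoxybenzyl)oxy]-8-(3-methylbutanoyloxy)-14-oxogermacra-1(10),4,11(13)-trien-12,6-olide | C=C1C(=O)O[C@@H]2/C=C(/COCc3ccc(OC)cc3)CC/C=C(/C=O)C[C@@H](OC(=O)CC(C)C)[C@@H]12 | intermediate
36 | (6R,7R,8R)-15-hydroxy-8-(3-methylbutanoyloxy)-14-oxogermacra-1(10),4,11(13)-trien-12,6-olide, both ring alkenes ring-cis, trans-fused lactone | C=C1C(=O)O[C@@H]2/C=C(/CO)CC/C=C(/C=O)C[C@@H](OC(=O)CC(C)C)[C@@H]12 | target

**Step count and risk**

Total step count: 22. Longest linear sequence: 17 steps (steps 1–4 or 5–8, then 10–22).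

The three steps most likely to fail:

1. Step 18. Closure of a strained ten-membered ring may lose to intermolecular olefination (cyclic dimers and oligomers). During the long reaction time the C10 carbanion may instead take the acyl group from O8, or the alkene geometry may erode. The fallback makes the same C1=C10 bond by ring-closing metathesis. It sets out from 27: olefination of the phosphonate with formaldehyde (K2CO3, aqueous HCHO, THF) should give the 2-methylene thioester acetal F1. Hydrolysis of the dioxolane (PPTS, wet acetone) should give the 2-methylene thioester aldehyde F2, and Lombardo methylenation (Zn, CH2Br2, TiCl4) the terminal diene F3. Ring-closing metathesis of F3 with the second-generation Hoveyda–Grubbs catalyst in dilute toluene at 80 °C, with loss of ethene, should give the ring-cis alkene that a ten-membered ring favours. The fallback comes back to the route at 30.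

2. Step 16. Substitution at the β-branched, β-acyloxy primary bromide may be slow, so that elimination or participation of the neighbouring ester takes over. The fallback moves the C9–C10 bond formation to the far more reactive α-bromo ketone and uses an amide that cannot lactonise easily. It sets out from 22: alkylation of the sodium salt of diethyl [2-(methoxy(methyl)amino)-2-oxoethyl]phosphonate (NaH, THF, 0 °C) should give the γ-keto phosphonoamide F4. Oxazaborolidine-catalysed reduction as in step 14 should give the C8 alcohol F5, and acylation with 24 (DMAP, pyridine) the isovalerate F6. Acetal hydrolysis (PPTS, wet acetone) should give the aldehyde F7, and LiCl/DBU macrocyclisation at high dilution the ten-membered Weinreb amide F8. Reduction of the amide with Cp2Zr(H)Cl in THF, which spares the isovalerate, comes back to the route at 31.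

3. Step 14. Facial control by the catalyst may be eroded by the adjacent C7 stereocentre or by uncatalysed reduction, and the β,γ-unsaturated α-bromo ketone may epimerise at C7. The fallback sets C8 by substrate control from the free C6 hydroxyl. It sets out from 19: excess chloromethyllithium (ICH2Cl, MeLi·LiBr, THF, −78 °C) should give the β-hydroxy chloromethyl ketone F9. Hydroxyl-directed reduction with Me4NBH(OAc)3 in MeCN/AcOH at −25 °C (intramolecular hydride delivery, 1,3-anti) should give the anti-diol chlorohydrin F10. K2CO3 in MeOH should close the terminal epoxy alcohol F11, and TBSOTf/2,6-lutidine at −78 °C should give the silyl ether epoxide F12. Opening of F12 at the terminal carbon with MgBr2·OEt2 comes back to the route at 23.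

**Further compounds**

F1 | step 18 | 2-methylene thioester acetal (S-ethyl 2-methylene analogue of 27 without phosphonate) | C=C(CO[Si](c1ccccc1)(c1ccccc1)C(C)(C)C)[C@@H]([C@H](O[Si](C)(C)C(C)(C)C)/C=C(/COCc1ccc(OC)cc1)CCC1OCCO1)[C@H](OC(=O)CC(C)C)CC(=C)C(=O)SCC
F2 | step 18 | 2-methylene thioester aldehyde | C=C(CO[Si](c1ccccc1)(c1ccccc1)C(C)(C)C)[C@@H]([C@H](O[Si](C)(C)C(C)(C)C)/C=C(/COCc1ccc(OC)cc1)CCC=O)[C@H](OC(=O)CC(C)C)CC(=C)C(=O)SCC
F3 | step 18 | terminal diene for ring-closing metathesis | C=C(CO[Si](c1ccccc1)(c1ccccc1)C(C)(C)C)[C@@H]([C@H](O[Si](C)(C)C(C)(C)C)/C=C(/COCc1ccc(OC)cc1)CCC=C)[C@H](OC(=O)CC(C)C)CC(=C)C(=O)SCC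
F4 | step 16 | γ-keto phosphonoamide | C=C(CO[Si](c1ccccc1)(c1ccccc1)C(C)(C)C)[C@@H]([C@H](O[Si](C)(C)C(C)(C)C)/C=C(/COCc1ccc(OC)cc1)CCC1OCCO1)C(=O)CC(C(=O)N(C)OC)P(=O)(OCC)OCC
F5 | step 16 | C8 alcohol of the phosphonoamide | C=C(CO[Si](c1ccccc1)(c1ccccc1)C(C)(C)C)[C@@H]([C@H](O[Si](C)(C)C(C)(C)C)/C=C(/COCc1ccc(OC)cc1)CCC1OCCO1)[C@H](O)CC(C(=O)N(C)OC)P(=O)(OCC)OCC
F6 | step 16 | C8 isovalerate of the phosphonoamide | C=C(CO[Si](c1ccccc1)(c1ccccc1)C(C)(C)C)[C@@H]([C@H](O[Si](C)(C)C(C)(C)C)/C=C(/COCc1ccc(OC)cc1)CCC1OCCO1)[C@H](OC(=O)CC(C)C)CC(C(=O)N(C)OC)P(=O)(OCC)OCC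
F7 | step 16 | C1 aldehyde of the phosphonoamide | C=C(CO[Si](c1ccccc1)(c1ccccc1)C(C)(C)C)[C@@H]([C@H](O[Si](C)(C)C(C)(C)C)/C=C(/COCc1ccc(OC)cc1)CCC=O)[C@H](OC(=O)CC(C)C)CC(C(=O)N(C)OC)P(=O)(OCC)OCC
F8 | step 16 | ten-membered Weinreb amide | C=C(CO[Si](c1ccccc1)(c1ccccc1)C(C)(C)C)[C@H]1[C@H](O[Si](C)(C)C(C)(C)C)/C=C(/COCc2ccc(OC)cc2)CC/C=C(/C(=O)N(C)OC)C[C@H]1OC(=O)CC(C)C
F9 | step 14 | β-hydroxy chloromethyl ketone | C=C(CO[Si](c1ccccc1)(c1ccccc1)C(C)(C)C)[C@@H]([C@H](O)/C=C(/COCc1ccc(OC)cc1)CCC1OCCO1)C(=O)CCl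
F10 | step 14 | anti-diol chlorohydrin | C=C(CO[Si](c1ccccc1)(c1ccccc1)C(C)(C)C)[C@@H]([C@H](O)/C=C(/COCc1ccc(OC)cc1)CCC1OCCO1)[C@H](O)CCl
F11 | step 14 | terminal epoxy alcohol | C=C(CO[Si](c1ccccc1)(c1ccccc1)C(C)(C)C)[C@@H]([C@H](O)/C=C(/COCc1ccc(OC)cc1)CCC1OCCO1)[C@H]1CO1
F12 | step 14 | silyl ether epoxide | C=C(CO[Si](c1ccccc1)(c1ccccc1)C(C)(C)C)[C@@H]([C@H](O[Si](C)(C)C(C)(C)C)/C=C(/COCc1ccc(OC)cc1)CCC1OCCO1)[C@H]1CO1
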